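Start from the amber and red runs: both were read at 90.0 min, the same time as the 1.5 h planned for the next flasks.

| setting | amber | red | Tuesday's | Wednesday's | Thursday's | Friday's | Monday's |
|---|---|---|---|---|---|---|---|
| Q | 0.067 M | 0.99 M | 0.10 M | 0.20 M | 0.40 M | 0.80 M | 1.5 M |
| remark | run made earlier | run made earlier |  |  |  |  |  |
| time |  |  | 1.5 h | 1.5 h | 1.5 h | 1.5 h | 1.5 h |

| run | time / min | Z / % |
|---|---|---|
| amber | 8.00 | 0.5 |
| amber | 15.0 | 1.0 |
| amber | 25.0 | 1.8 |
| amber | 50.0 | 4.2 |
| amber | 90.0 | 7.6 |
| red | 20.0 | 1.5 |
| red | 40.0 | 4.3 |
| red | 50.0 | 6.2 |
| red | 80.0 | 8.7 |
| red | 90.0 | 10.7 |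

(readings scatter by 0.5 percentage points)

- a reading or a percentage of Z counts all its forms, free or not
- the concentration of Z that is asked is that of its free form alone
- "hardly changes" means that all values lie within two and a half points (for a concentration: within two and a half percent of the largest)

- [Z] (only what is free in solution) at the end for Tuesday's, Wednesday's, Thursday's, Friday's, Monday's, in this order
- how the row runs (hardly changes / falls, then rises / rises, then falls / rises all the way / falls all the way)

Decide how far up the charge to go, and judge that by how counted Z follows the charge. Amber, charged with 0.067 M, read 7.6 % of its Q as Z at that time, and red, charged with 0.99 M, read 10.7 %. From these two readings reckon the charge exponent 1.13, the percent change of counted Z at the end per percent of charge, or apparent order. Treat it as a reading, since each share behind it carries a scatter of 0.5 percentage points. It stands above one, so expect counted Z to grow a little faster than the charge.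

Now carry it from amber to Monday's charge of 1.5 M, which lies beyond red's. My own reckoning puts Monday's counted Z at 0.169 M. Take this as an estimate of Z in all its forms together, since that is what the readings count, and they don't show how much of it is free. So keep Monday's charge in the plan, but measure the free form apart.

The forecast runs from 0.0079 M to 0.177 M, rises all the way, and on free Z it says: “I take Z as essentially all free”.

Monday's flask gives 0.0525 M of free Z, about a third of the 0.162 M it counts, and the row rises all the way.

    Q ⇌ D (K = 0.210, k = 0.00970 min⁻¹)
    Q + Z ⇌ J, settled at all times (K = 2.00 M⁻¹)
    D ⇌ Z (K = 0.790, k = 0.0130 min⁻¹)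

Monday's J stands at 14.6 % of the Q charged, each J counted as two. Its free Z has a local order of 0.45, lower than the charge exponent of 1.13, which was read on counted Z. On Thursday's charge of 0.40 M the exponent gives 0.0383 M counted, and Thursday's flask counts 0.0376 M, of which 0.0237 M is free.

(The readings are simulated for an exercise, and the scatter is random.)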